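The ratio I reckoned with was the time allowed over the time needed to fill a flask's room. The room is the partner charge less what the protic impurity can take, as fractions of the solid substrate charged. Initiating radicals start a chain: the first chain carrier turns partner into product, and the second chain carrier regenerates it from dissolved starting material, while the impurity quenches partner one for one.

| setting | elm | birch | maple | ochre | blue |
|---|---|---|---|---|---|
| solid substrate | 0.20 M | 0.20 M | 0.20 M | 0.20 M | 0.20 M |
| partner | 0.95 equiv | 0.95 equiv | 0.79 equiv | 0.470 equiv | 0.950 equiv |
| protic impurity | 0.040 M | 0.040 M | 0.040 M | 0.0400 M | 0.0400 M |
| initiator | 4.2 mol% | 8.3 mol% | 2 mol% | 8 mol% | 2 mol% |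
| remark | run made earlier | run made earlier | run made earlier |  |  |
| time |  |  |  | 40 min | 40 min |

| elm: time / min | elm: product / % | birch: time / min | birch: product / % | maple: time / min | maple: product / % |
|---|---|---|---|---|---|
| 5.00 | 9.3 | 2.50 | 5.1 | 2.50 | 2.9 |
| 10.0 | 18.1 | 8.00 | 18.9 | 8.00 | 8.7 |
| 15.0 | 24.3 | 12.0 | 26.4 | 12.0 | 11.1 |
| 20.0 | 30.8 | 20.0 | 38.7 | 20.0 | 17.5 |

(standard deviation of a reading: 0.5 percentage points)

- in percentages every species weighs as the solid substrate in it: one ended chains A counts as two
- as a solid, counted per litre of solution: solid substrate
- reactions considered so far: initiator -> 2 initiating radical; starting material + initiating radical -> capped initiator + first chain carrier; partner + first chain carrier -> product + second chain carrier; starting material + second chain carrier -> released group + first chain carrier; 2 first chain carrier -> ended chains A; 2 second chain carrier -> ended chains B; solid substrate <-> starting material; partner + protic impurity -> quenched reagent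
- at the start none of the solid substrate is in solution
- what has only dissolved of solid substrate counts as not reacted

- the winner by amount of product, in percent of the solid substrate charged; "neither" if no more than 2 percentage points parts them (ochre / blue / neither)
- how much product is there at the end, in percent of the solid substrate charged: ochre
- how much product is there at the end, in percent of the solid substrate charged: blue

The impurity's share is 0.200, and I counted it as taken in full, so ochre's room is 0.270 and blue's 0.750. I froze the chain carriers at a steady level, and I froze the early rate per equivalent of partner at each loading. This turnover constant, a pseudo-first-order constant, reads 0.0249 /min from birch at 8.3 mol%, which I took for ochre's 8 mol%. Maple gives 0.0138 /min at blue's 2 mol%.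

The ladder then has three rungs. Ochre's fill time comes first at 23.1 min, the window of 40 min is next, and blue's fill time is last at 57.4 min. Letting the room fill exponentially, I reckoned 22.2% for ochre, which is 82.2% of its room, and 37.7% for blue, which is 50.3% of its room.

The forecast named blue, with ochre at 24% (19% to 33%) and blue at 31% (26% to 37%), saying “The impurity can destroy 20 percentage points of partner, leaving a cap near 27% if quenching is fast”. My ochre lay lower and my blue higher.

The flask gave blue, with ochre at 22.5% and blue at 35.3%, so the forecast held.

    initiator → 2 initiating radical (k = 0.0187 /min)
    starting material + initiating radical → capped initiator + first chain carrier (k = 1.74 × 10⁵ /M/s)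
    partner + first chain carrier → product + second chain carrier (k = 3.32 × 10⁵ /M/min)
    starting material + second chain carrier → released group + first chain carrier (k = 2.55 × 10⁵ /M/min)
    2 first chain carrier → ended chains A (k = 3.70 × 10⁸ /M/s)
    2 second chain carrier → ended chains B (k = 6.60 × 10⁶ /M/s)
    solid substrate ⇌ starting material, rate k7*(cs7 - [starting material]) while solid is left; crystals form when [starting material] > cs7 (solubility = 0.130 M, k = 0.342 /min)
    partner + protic impurity → quenched reagent (k = 1.79 /M/min)

Ochre and blue differ in two settings. Ochre's greater loading helped it, for at blue's loading ochre gives 14.6% instead of 22.5%, while its smaller partner charge held it back, for with blue's charge ochre gives 54.2%, which is 41% of what ochre is missing. The low solubility of starting material, which my reckoning never used, makes no difference to ochre's product.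

A neighbour of ochre charged with 1.20 equiv of partner has room 1.00, and the same constant gives a fill time of 33.5 min and 69.7% of product. The computed flask gives 71.1%.

The numbers in the tables are simulated for substances that don't exist; scatter was added.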